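## Retrosynthetic overview

1. The triene is attached last, by Horner–Wadsworth–Emmons olefination of a dioxolane 7-oxoheptyl acid with a (2E,5Z)-octa-2,5-dienyl phosphonate. The saturated spacer comes from Wittig extension and diimide reduction of one two-carbon arm, the acetic acid from oxidation of the other.
2. Both arms are the homotopic 2-hydroxyethyl groups of a C2-symmetric trans-3,5-bis(2-hydroxyethyl)-3,5-dimethyl-1,2-dioxolane; the two ring methyls of the target are trans, so its core is C2-symmetric.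
3. Key disconnection (the only ring, formed once): both peroxide C–O bonds are cut to H2O2 and (R,R)-bis(2-methyloxetan-2-yl)methane. Forward, H2O2 opens one oxetane at its quaternary carbon; the tertiary hydroperoxide then closes the 1,2-dioxolane by 5-exo opening of the second oxetane at the quaternary carbon that will carry the long chain. Each event inverts.
4. Enabling feature: two strained oxetane rings whose fully substituted, methyl-bearing C2 atoms are 1,3-related through one CH2 (the C–CH2–C unit of the dioxolane); their ring CH2CH2O atoms are delivered as the two arms.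
5. The bis-oxetane comes from penta-1,4-diyne by double carboalumination/hydroxymethylation and two Sharpless epoxidation / Red-Al / etherification cycles, which set both tertiary C–O stereocentres under reagent control.

Key step: step 11

Remark: it is assumed that 2-(4-bromobutyl)-1,3-dioxolane and (Z)-pent-2-en-1-ol are purchased and that penta-1,4-diyne is handled only as a cold stock solution.

## Route

Step 1
Reactants: 1 3-bromoprop-1-yne (propargyl bromide); 2 ethynylmagnesium bromide
Product: 3 penta-1,4-diyne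
Conditions: CuCl (cat.), THF, 0 → 45 °C; product kept as a cold solution
Reagents that add atoms: none
Why: Copper-catalysed SN2 coupling of an alkynyl Grignard reagent with a propargylic bromide should give the skipped diyne, the copper catalyst keeping attack at the CH2 terminus rather than the allene-forming SN2' mode.

Step 2
Reactants: 3 penta-1,4-diyne
Product: 5 (2E,5E)-3,5-dimethylhepta-2,5-diene-1,7-diol, via bis(alkenylalane) 4 (not isolated)
Conditions: Me3Al, Cp2ZrCl2 (zirconocene dichloride, cat.), CH2Cl2, 0 °C → rt; then (CH2O)n, THF, 0 °C → rt; aqueous work-up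
Reagents that add atoms: trimethylaluminium, C[Al](C)C; formaldehyde (as paraformaldehyde), C=O
Why: Zirconium-catalysed methylalumination (Negishi carboalumination) adds CH3 and Al syn across each terminal alkyne with methyl on the internal carbon, and hydroxymethylation of the alkenyl–Al bonds with retention should fix both trisubstituted alkenes as E.

Step 3
Reactants: 5 (2E,5E)-3,5-dimethylhepta-2,5-diene-1,7-diol
Product: 6 (2E,5E)-7-{[tert-butyl(dimethyl)silyl]oxy}-3,5-dimethylhepta-2,5-dien-1-ol
Conditions: NaH (1.0 equiv), THF, 0 °C; TBSCl (1.0 equiv); unreacted 5 recycled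
Reagents that add atoms: tert-butyldimethylsilyl chloride, CC(C)(C)[Si](C)(C)Cl
Why: Monosilylation of a symmetrical diol through its mono-sodium alkoxide; the two hydroxyls are homotopic, so only one mono-ether can form.

Step 4
Reactants: 6 mono-silyl ether
Product: 7 [(2S,3S)-3-[(2E)-4-{[tert-butyl(dimethyl)silyl]oxy}-2-methylbut-2-en-1-yl]-3-methyloxiran-2-yl]methanol
Conditions: Ti(OiPr)4 (cat.), L-(+)-diisopropyl tartrate (cat.), t-BuOOH, 4 Å MS, CH2Cl2, −20 °C
Reagents that add atoms: tert-butyl hydroperoxide, CC(C)(C)OO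
Why: Sharpless asymmetric epoxidation acts only on the free (E)-3,3-disubstituted allylic alcohol, and the L-(+)-tartrate ligand should deliver oxygen to the face that gives the (2S,3S)-epoxide, as with geraniol.

Step 5
Reactants: 7 epoxy alcohol
Product: 8 (3S,5E)-7-{[tert-butyl(dimethyl)silyl]oxy}-3,5-dimethylhept-5-ene-1,3-diol
Conditions: NaAlH2(OCH2CH2OMe)2 (Red-Al), THF, 0 °C; aq. NaOH work-up
Reagents that add atoms: none
Why: Hydroxyl-directed reductive opening of a 2,3-epoxy alcohol with Red-Al delivers hydride to C2, giving the 1,3-diol while the tertiary C–O bond and its configuration stay intact.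

Step 6
Reactants: 8 1,3-diol
Product: 10 tert-butyl(dimethyl){[(2E)-3-methyl-4-[(2S)-2-methyloxetan-2-yl]but-2-en-1-yl]oxy}silane, via primary monotosylate 9 (not isolated)
Conditions: n-BuLi (1.0 equiv), THF, 0 °C; TsCl (1.0 equiv); n-BuLi (1.0 equiv), 0 → 60 °C
Reagents that add atoms: none
Why: Sulfonylation of the primary alkoxide followed by intramolecular Williamson etherification (4-exo-tet) by the tertiary alkoxide forms the oxetane with retention at the quaternary carbon, and no second free hydroxyl is present to divert closure to a six-membered ether.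

Step 7
Reactants: 10 oxetane silyl ether
Product: 11 (2E)-3-methyl-4-[(2S)-2-methyloxetan-2-yl]but-2-en-1-ol
Conditions: TBAF, THF, 0 °C → rt
Reagents that add atoms: none
Why: Fluoride cleaves the allylic silyl ether, and oxetanes are inert to TBAF.

Step 8
Reactants: 11 oxetane allylic alcohol
Product: 12 [(2S,3S)-3-methyl-3-{[(2R)-2-methyloxetan-2-yl]methyl}oxiran-2-yl]methanol
Conditions: Ti(OiPr)4 (cat.), L-(+)-diisopropyl tartrate (cat.), t-BuOOH, 4 Å MS, CH2Cl2, −20 °C
Reagents that add atoms: tert-butyl hydroperoxide, CC(C)(C)OO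
Why: A second Sharpless asymmetric epoxidation under reagent control sets the second tertiary C–O centre as (3S); the weakly Lewis-acidic titanium tartrate complex should not open the 2,2-dialkyl oxetane at −20 °C.

Step 9
Reactants: 12 oxetane epoxy alcohol
Product: 13 (3R)-3-methyl-4-[(2R)-2-methyloxetan-2-yl]butane-1,3-diol
Conditions: NaAlH2(OCH2CH2OMe)2 (Red-Al), THF, 0 °C; aq. NaOH work-up
Reagents that add atoms: none
Why: Hydroxyl-directed hydride delivery to C2 of the epoxy alcohol gives the 1,3-diol with the tertiary C–O bond untouched, and the hindered oxetane is not reduced at 0 °C.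

Step 10
Reactants: 13 oxetane 1,3-diol
Product: 15 (2R,2'R)-2,2'-methylenebis(2-methyloxetane), via primary monotosylate 14 (not isolated)
Conditions: n-BuLi (1.0 equiv), THF, 0 °C; TsCl (1.0 equiv); n-BuLi (1.0 equiv), 0 → 60 °C
Reagents that add atoms: none
Why: The same one-pot sulfonylation and 4-exo-tet Williamson closure, with retention at the quaternary carbon, should give the C2-symmetric bis-oxetane; the first oxetane oxygen is an ether and cannot compete.

Step 11
Reactants: 15 (2R,2'R)-2,2'-methylenebis(2-methyloxetane)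
Product: 17 2,2'-[(3S,5S)-3,5-dimethyl-1,2-dioxolane-3,5-diyl]di(ethan-1-ol), via hydroperoxy oxetane 16 (not isolated)
Conditions: anhydrous H2O2 in Et2O (1.5 equiv), TMSOTf (0.2 equiv), Et2O, dilute, −78 → 0 °C; pyridine, aq. NaHCO3
Reagents that add atoms: hydrogen peroxide, OO
Why: TMSOTf activates one oxetane oxygen and H2O2 attacks the fully substituted ring carbon from the rear (borderline SN2 on a tight ion pair) to give tertiary hydroperoxide 16, whose OOH then opens the second activated oxetane at its quaternary carbon and so forms the ring-closing O–C bond of the 1,2-dioxolane. The closest known reaction types are the Lewis-acid-mediated perhydrolysis of enantioenriched 2,2-disubstituted oxetanes to 3-hydroperoxy alkanols and the acid-mediated cyclisation of oxetane-tethered hydroperoxides to 1,2-dioxolanes, here run in tandem. The dioxolane closes in the 5-exo-tet mode, since attack on the oxetane CH2–O carbon would need a seven-membered ring. Each new quaternary stereocentre is controlled by inversion at an (R)-oxetane carbon fixed earlier by Sharpless epoxidation, so (R,R)-15 should give the (3S,5S) trans diol, and a single stereochemical leak would give the separable meso cis diol rather than the enantiomer. The step needs attack at the tertiary rather than the primary C–O carbon, secured by the cation-stabilising methyl-bearing quaternary centres, and capture of the second oxetane by OOH rather than by the primary hydroxyl freed in the first opening or by a second H2O2, secured by the 5-exo geometry (the competing 6-exo ether closure must pass through a chair with a 1,3-diaxial pair on the two quaternary carbons) and by limiting H2O2 under dilution. Because the product is C2-symmetric its two hydroxyethyl arms are homotopic, so the carbon attacked last is simply the one whose arm is later extended to the chain.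

Step 12
Reactants: 17 dioxolane diol
Product: 18 2,2'-[(3R,5R)-3,5-dimethyl-1,2-dioxolane-3,5-diyl]diacetaldehyde
Conditions: Dess–Martin periodinane (2.4 equiv), CH2Cl2, 0 °C → rt; used without storage
Reagents that add atoms: none
Why: Dess–Martin oxidation converts both homotopic primary alcohols under neutral, non-basic conditions that the β-peroxy aldehyde groups should tolerate, and C2 symmetry is kept.

Step 13
Reactants: 19 2-(4-bromobutyl)-1,3-dioxolane
Product: 20 [4-(1,3-dioxolan-2-yl)butyl](triphenyl)phosphonium bromide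
Conditions: PPh3, MeCN, 80 °C
Reagents that add atoms: triphenylphosphine, c1ccc(cc1)P(c1ccccc1)c1ccccc1
Why: SN2 quaternisation of triphenylphosphine by the primary bromide.

Step 14
Reactants: 18 dialdehyde; 20 phosphonium bromide
Product: 22 2-[(3R,5S)-5-[(2Z)-6-(1,3-dioxolan-2-yl)hex-2-en-1-yl]-3,5-dimethyl-1,2-dioxolan-3-yl]acetaldehyde, via phosphorus ylide 21 (not isolated)
Conditions: 20 (0.9 equiv), NaHMDS (0.9 equiv), THF, 0 °C; added slowly to 18, THF, −78 → 0 °C; unreacted 18 recovered
Reagents that add atoms: none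
Why: Wittig olefination with a sub-stoichiometric salt-free non-stabilised ylide at −78 °C: the two formyl arms of the C2-symmetric dialdehyde are homotopic so mono-olefination gives one compound, carbonyl addition should outrun enolisation of the β-peroxy aldehyde, and the kinetic Z alkene (removed later) results.

Step 15
Reactants: 22 alkenyl aldehyde
Product: 23 2-[(3R,5S)-5-[(2Z)-6-(1,3-dioxolan-2-yl)hex-2-en-1-yl]-3,5-dimethyl-1,2-dioxolan-3-yl]acetic acid
Conditions: NaClO2, NaH2PO4, 2-methyl-2-butene, t-BuOH/H2O, 0 °C → rt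
Reagents that add atoms: sodium chlorite, [Na+].[O-]Cl=O
Why: Pinnick oxidation of the remaining aldehyde under buffered, base-free conditions (so the β-peroxy carbonyl cannot eliminate), with 2-methyl-2-butene scavenging HOCl from the alkene.

Step 16
Reactants: 23 alkenyl acid
Product: 24 2-[(3R,5S)-5-[6-(1,3-dioxolan-2-yl)hexyl]-3,5-dimethyl-1,2-dioxolan-3-yl]acetic acid
Conditions: TsNHNH2 (excess, portionwise), NaOAc, DME/H2O, 80 °C
Reagents that add atoms: none
Why: Diimide reduction transfers H2 to the isolated C=C by a concerted syn pathway and leaves the O–O bond (which catalytic hydrogenation would cleave), the acetal and the carboxylate untouched.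

Step 17
Reactants: 24 acetal acid
Product: 25 2-[(3R,5S)-3,5-dimethyl-5-(7-oxoheptyl)-1,2-dioxolan-3-yl]acetic acid
Conditions: TsOH·H2O (cat.), acetone/H2O, rt
Reagents that add atoms: water, O
Why: Acid-catalysed hydrolysis (transacetalisation) of the dioxolane acetal; the fully substituted dialkyl peroxide is stable to dilute acid.

Step 18
Reactants: 26 (2Z)-pent-2-en-1-ol
Product: 27 (2Z)-1-bromopent-2-ene
Conditions: PBr3 (0.4 equiv), pyridine (cat.), Et2O, −10 °C
Reagents that add atoms: phosphorus tribromide, BrP(Br)Br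
Why: SN2 bromination of the primary allylic alcohol through its phosphite ester at low temperature should keep the Z geometry.

Step 19
Reactants: 27 (2Z)-1-bromopent-2-ene; 28 prop-2-yn-1-ol
Product: 29 (5Z)-oct-5-en-2-yn-1-ol
Conditions: CuI (cat.), NaI, Cs2CO3, DMF, rt
Reagents that add atoms: none
Why: Copper-catalysed coupling of a terminal alkyne with a primary allylic halide (SN2 at the CH2 terminus) gives the skipped enyne with the Z alkene intact.

Step 20
Reactants: 29 (5Z)-oct-5-en-2-yn-1-ol
Product: 30 (2E,5Z)-octa-2,5-dien-1-ol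
Conditions: LiAlH4, THF, 0 °C → reflux; aqueous work-up
Reagents that add atoms: none
Why: Hydroxyl-directed trans-hydroalumination of the propargylic alcohol with LiAlH4 gives the (E)-allylic alcohol, and the isolated Z alkene is not reduced.

Step 21
Reactants: 30 (2E,5Z)-octa-2,5-dien-1-ol
Product: 31 (2E,5Z)-1-bromoocta-2,5-diene
Conditions: CBr4, PPh3, CH2Cl2, −20 → 0 °C
Reagents that add atoms: carbon tetrabromide, BrC(Br)(Br)Br
Why: Appel bromination under neutral conditions should convert the primary allylic alcohol to the bromide without allylic transposition or alkene isomerisation.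

Step 22
Reactants: 31 (2E,5Z)-1-bromoocta-2,5-diene
Product: 32 diethyl [(2E,5Z)-octa-2,5-dien-1-yl]phosphonate
Conditions: P(OEt)3 (neat), 120 °C
Reagents that add atoms: triethyl phosphite, CCOP(OCC)OCC
Why: Michaelis–Arbuzov reaction of the primary allylic bromide with triethyl phosphite.

Step 23
Reactants: 25 aldehyde acid; 32 dienyl phosphonate
Product: 34 2-[(3R,5S)-3,5-dimethyl-5-[(7E,9E,12Z)-pentadeca-7,9,12-trien-1-yl]-1,2-dioxolan-3-yl]acetic acid, via lithiated phosphonate 33 (not isolated)
Conditions: 32 (2.3 equiv), LiHMDS (2.2 equiv), THF/DMPU, −78 °C; then 25, −78 °C → rt; dil. acid work-up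
Reagents that add atoms: none
Why: Horner–Wadsworth–Emmons olefination: the α-lithiated allylic phosphonate (in excess to cover the acid proton) adds through its α-carbon to the aldehyde and syn-eliminates diethyl phosphate to give the new C=C predominantly E, while the 2E and 5Z alkenes of the reagent are carried through and the dioxolane, which has no hydrogen on its oxygen-bearing carbons, should survive the base.

## Compound list

1 | 3-bromoprop-1-yne | C#CCBr | starting material
2 | ethynylmagnesium bromide | C#C[Mg]Br | starting material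
3 | penta-1,4-diyne | C#CCC#C | intermediate
4 | (1E,4E)-(2,4-dimethylpenta-1,4-diene-1,5-diyl)bis(dimethylalumane) | C[Al](C)/C=C(\C)C/C(C)=C/[Al](C)C | intermediate
5 | (2E,5E)-3,5-dimethylhepta-2,5-diene-1,7-diol | OC/C=C(\C)C/C(C)=C/CO | intermediate
6 | (2E,5E)-7-{[tert-butyl(dimethyl)silyl]oxy}-3,5-dimethylhepta-2,5-dien-1-ol | CC(C)(C)[Si](C)(C)OC/C=C(\C)C/C(C)=C/CO | intermediate
7 | [(2S,3S)-3-[(2E)-4-{[tert-butyl(dimethyl)silyl]oxy}-2-methylbut-2-en-1-yl]-3-methyloxiran-2-yl]methanol | OC[C@@H]1O[C@@]1(C)C/C(C)=C/CO[Si](C)(C)C(C)(C)C | intermediate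
8 | (3S,5E)-7-{[tert-butyl(dimethyl)silyl]oxy}-3,5-dimethylhept-5-ene-1,3-diol | OCC[C@@](C)(O)C/C(C)=C/CO[Si](C)(C)C(C)(C)C | intermediate
9 | (3S,5E)-7-{[tert-butyl(dimethyl)silyl]oxy}-3-hydroxy-3,5-dimethylhept-5-en-1-yl 4-methylbenzenesulfonate | Cc1ccc(cc1)S(=O)(=O)OCC[C@@](C)(O)C/C(C)=C/CO[Si](C)(C)C(C)(C)C | intermediate
10 | tert-butyl(dimethyl){[(2E)-3-methyl-4-[(2S)-2-methyloxetan-2-yl]but-2-en-1-yl]oxy}silane | CC(C)(C)[Si](C)(C)OC/C=C(\C)C[C@@]1(C)CCO1 | intermediate
11 | (2E)-3-methyl-4-[(2S)-2-methyloxetan-2-yl]but-2-en-1-ol | OC/C=C(\C)C[C@@]1(C)CCO1 | intermediate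
12 | [(2S,3S)-3-methyl-3-{[(2R)-2-methyloxetan-2-yl]methyl}oxiran-2-yl]methanol | OC[C@@H]1O[C@@]1(C)C[C@@]1(C)CCO1 | intermediate
13 | (3R)-3-methyl-4-[(2R)-2-methyloxetan-2-yl]butane-1,3-diol | OCC[C@@](C)(O)C[C@@]1(C)CCO1 | intermediate
14 | (3R)-3-hydroxy-3-methyl-4-[(2R)-2-methyloxetan-2-yl]butyl 4-methylbenzenesulfonate | Cc1ccc(cc1)S(=O)(=O)OCC[C@@](C)(O)C[C@@]1(C)CCO1 | intermediate
15 | (2R,2'R)-2,2'-methylenebis(2-methyloxetane) | C([C@@]1(C)CCO1)[C@@]1(C)CCO1 | intermediate
16 | (3S)-3-hydroperoxy-3-methyl-4-[(2R)-2-methyloxetan-2-yl]butan-1-ol | OCC[C@](C)(OO)C[C@@]1(C)CCO1 | intermediate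
17 | 2,2'-[(3S,5S)-3,5-dimethyl-1,2-dioxolane-3,5-diyl]di(ethan-1-ol) | OCC[C@@]1(C)C[C@](C)(CCO)OO1 | intermediate
18 | 2,2'-[(3R,5R)-3,5-dimethyl-1,2-dioxolane-3,5-diyl]diacetaldehyde | O=CC[C@@]1(C)C[C@](C)(CC=O)OO1 | intermediate
19 | 2-(4-bromobutyl)-1,3-dioxolane | BrCCCCC1OCCO1 | starting material
20 | [4-(1,3-dioxolan-2-yl)butyl](triphenyl)phosphonium bromide | [Br-].C1COC(O1)CCCC[P+](c1ccccc1)(c1ccccc1)c1ccccc1 | intermediate
21 | [4-(1,3-dioxolan-2-yl)butylidene](triphenyl)phosphorane | C1COC(O1)CCCC=P(c1ccccc1)(c1ccccc1)c1ccccc1 | intermediate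
22 | 2-[(3R,5S)-5-[(2Z)-6-(1,3-dioxolan-2-yl)hex-2-en-1-yl]-3,5-dimethyl-1,2-dioxolan-3-yl]acetaldehyde | C1COC(O1)CCC/C=C\C[C@@]1(C)C[C@](C)(CC=O)OO1 | intermediate
23 | 2-[(3R,5S)-5-[(2Z)-6-(1,3-dioxolan-2-yl)hex-2-en-1-yl]-3,5-dimethyl-1,2-dioxolan-3-yl]acetic acid | C1COC(O1)CCC/C=C\C[C@@]1(C)C[C@](C)(CC(=O)O)OO1 | intermediate
24 | 2-[(3R,5S)-5-[6-(1,3-dioxolan-2-yl)hexyl]-3,5-dimethyl-1,2-dioxolan-3-yl]acetic acid | C1COC(O1)CCCCCC[C@@]1(C)C[C@](C)(CC(=O)O)OO1 | intermediate
25 | 2-[(3R,5S)-3,5-dimethyl-5-(7-oxoheptyl)-1,2-dioxolan-3-yl]acetic acid | O=CCCCCCC[C@@]1(C)C[C@](C)(CC(=O)O)OO1 | intermediate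
26 | (2Z)-pent-2-en-1-ol | CC/C=C\CO | starting material
27 | (2Z)-1-bromopent-2-ene | CC/C=C\CBr | intermediate
28 | prop-2-yn-1-ol | C#CCO | starting material
29 | (5Z)-oct-5-en-2-yn-1-ol | CC/C=C\CC#CCO | intermediate
30 | (2E,5Z)-octa-2,5-dien-1-ol | CC/C=C\C/C=C/CO | intermediate
31 | (2E,5Z)-1-bromoocta-2,5-diene | CC/C=C\C/C=C/CBr | intermediate
32 | diethyl [(2E,5Z)-octa-2,5-dien-1-yl]phosphonate | CC/C=C\C/C=C/CP(=O)(OCC)OCC | intermediate
33 | lithium salt of diethyl [(2E,5Z)-octa-2,5-dien-1-yl]phosphonate α-carbanion | [Li+].CC/C=C\C/C=C/[CH-]P(=O)(OCC)OCC | intermediate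
34 | 2-[(3R,5S)-3,5-dimethyl-5-[(7E,9E,12Z)-pentadeca-7,9,12-trien-1-yl]-1,2-dioxolan-3-yl]acetic acid | CC/C=C\C/C=C/C=C/CCCCCC[C@@]1(C)C[C@](C)(CC(=O)O)OO1 | target

Note: some descriptors change between consecutive compounds (11 → 12, 17 → 18, 18 → 22) only because CIP priorities change; no stereocentre is touched after step 11.

## Step count and risks

Total step count: 23. Longest linear sequence: 17 steps (steps 1–12, 14–17 and 23).

**Step 11 (key step).** What may go wrong: the primary hydroxyl freed in the first ring opening, or a second molecule of H2O2, may capture the second oxetane; ionisation at the tertiary carbon may erode the inversion or lead to elimination.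
Fallback (oxirane instead of oxetane strain release; sets out from 5, comes back at 18): 5 should undergo double Sharpless epoxidation (Ti(OiPr)4, L-(+)-diisopropyl tartrate, t-BuOOH) to (2S,3S,5S,6S)-2,3:5,6-diepoxy-3,5-dimethylheptane-1,7-diol F1. Ethereal H2O2 with catalytic phosphomolybdic acid H3PMo12O40 should open one trisubstituted epoxide at its tertiary carbon and let the hydroperoxide open the second in the 5-exo mode, each with inversion, to give (1S,1'S)-1,1'-[(3R,5R)-3,5-dimethyl-1,2-dioxolane-3,5-diyl]di(ethane-1,2-diol) F2. NaIO4 cleavage of both glycols should give (3R,5R)-3,5-dimethyl-1,2-dioxolane-3,5-dicarbaldehyde F3, a non-enolisable α-peroxy dialdehyde. Double Wittig methoxymethylenation (Ph3P=CHOMe) should give (3R,5R)-3,5-bis(2-methoxyethenyl)-3,5-dimethyl-1,2-dioxolane F4, and dilute aqueous acid should hydrolyse both enol ethers to 18.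

**Step 14.** What may go wrong: olefination of both formyl arms, and base-induced β-elimination that opens the peroxide through the enolate of the β-peroxy aldehyde.
Fallback (polarity inversion, no β-peroxy carbonyl under base; sets out from 17, comes back at 24): monotosylation of 17 (TsCl, 1 equiv, pyridine) should give 2-[(3S,5S)-5-(2-hydroxyethyl)-3,5-dimethyl-1,2-dioxolan-3-yl]ethyl 4-methylbenzenesulfonate F5. Displacement with sodium 1-phenyl-1H-tetrazole-5-thiolate in DMF should give 2-[(3S,5R)-3,5-dimethyl-5-{2-[(1-phenyl-1H-tetrazol-5-yl)sulfanyl]ethyl}-1,2-dioxolan-3-yl]ethan-1-ol F6. Oxidation with H2O2 and catalytic (NH4)6Mo7O24 should give 2-[(3S,5R)-3,5-dimethyl-5-{2-[(1-phenyl-1H-tetrazol-5-yl)sulfonyl]ethyl}-1,2-dioxolan-3-yl]ethan-1-ol F7. Julia–Kocienski olefination (KHMDS, 2.2 equiv, DME, −60 °C) with 4-(1,3-dioxolan-2-yl)butanal should give 2-[(3S,5S)-5-[(2E)-6-(1,3-dioxolan-2-yl)hex-2-en-1-yl]-3,5-dimethyl-1,2-dioxolan-3-yl]ethan-1-ol F8. Diimide reduction (TsNHNH2, NaOAc) should give 2-[(3S,5S)-5-[6-(1,3-dioxolan-2-yl)hexyl]-3,5-dimethyl-1,2-dioxolan-3-yl]ethan-1-ol F9, and TEMPO/PhI(OAc)2 oxidation in buffered MeCN/H2O should convert the hydroxyethyl arm to the acid 24.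

**Step 23.** What may go wrong: incomplete E selectivity at the new C=C, or stalling at the β-hydroxy phosphonate, giving a geometrical mixture that is hard to separate at the acid stage.
Fallback (stereospecific cross-coupling instead of olefination; sets out from 25, with the partner made from 27 and 2, and comes back at 34): boron-Wittig reaction of 25 with CH2(Bpin)2 and LiTMP should give 2-[(3R,5S)-3,5-dimethyl-5-[(7E)-8-(4,4,5,5-tetramethyl-1,3,2-dioxaborolan-2-yl)oct-7-en-1-yl]-1,2-dioxolan-3-yl]acetic acid F10. Separately, CuCl-catalysed coupling of 27 with 2 should give (4Z)-hept-4-en-1-yne F11, and hydrozirconation with Cp2Zr(H)Cl followed by I2 should give (1E,4Z)-1-iodohepta-1,4-diene F12. Suzuki–Miyaura coupling of F10 with F12 (Pd(PPh3)4, aq. Cs2CO3, THF, rt) should form the diene with both geometries retained and give 34.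

Further compounds
F1 | step 11 | (2S,3S,5S,6S)-2,3:5,6-diepoxy-3,5-dimethylheptane-1,7-diol | OC[C@@H]1O[C@@]1(C)C[C@]1(C)O[C@H]1CO
F2 | step 11 | (1S,1'S)-1,1'-[(3R,5R)-3,5-dimethyl-1,2-dioxolane-3,5-diyl]di(ethane-1,2-diol) | OC[C@H](O)[C@@]1(C)C[C@](C)([C@@H](O)CO)OO1
F3 | step 11 | (3R,5R)-3,5-dimethyl-1,2-dioxolane-3,5-dicarbaldehyde | O=C[C@@]1(C)C[C@](C)(C=O)OO1
F4 | step 11 | (3R,5R)-3,5-bis(2-methoxyethenyl)-3,5-dimethyl-1,2-dioxolane | COC=C[C@@]1(C)C[C@](C)(C=COC)OO1
F5 | step 14 | 2-[(3S,5S)-5-(2-hydroxyethyl)-3,5-dimethyl-1,2-dioxolan-3-yl]ethyl 4-methylbenzenesulfonate | Cc1ccc(cc1)S(=O)(=O)OCC[C@@]1(C)C[C@](C)(CCO)OO1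
F6 | step 14 | 2-[(3S,5R)-3,5-dimethyl-5-{2-[(1-phenyl-1H-tetrazol-5-yl)sulfanyl]ethyl}-1,2-dioxolan-3-yl]ethan-1-ol | c1ccc(cc1)-n1nnnc1SCC[C@@]1(C)C[C@](C)(CCO)OO1
F7 | step 14 | 2-[(3S,5R)-3,5-dimethyl-5-{2-[(1-phenyl-1H-tetrazol-5-yl)sulfonyl]ethyl}-1,2-dioxolan-3-yl]ethan-1-ol | O=S(=O)(CC[C@@]1(C)C[C@](C)(CCO)OO1)c1nnnn1-c1ccccc1
F8 | step 14 | 2-[(3S,5S)-5-[(2E)-6-(1,3-dioxolan-2-yl)hex-2-en-1-yl]-3,5-dimethyl-1,2-dioxolan-3-yl]ethan-1-ol | C1COC(O1)CCC/C=C/C[C@@]1(C)C[C@](C)(CCO)OO1
F9 | step 14 | 2-[(3S,5S)-5-[6-(1,3-dioxolan-2-yl)hexyl]-3,5-dimethyl-1,2-dioxolan-3-yl]ethan-1-ol | C1COC(O1)CCCCCC[C@@]1(C)C[C@](C)(CCO)OO1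
F10 | step 23 | 2-[(3R,5S)-3,5-dimethyl-5-[(7E)-8-(4,4,5,5-tetramethyl-1,3,2-dioxaborolan-2-yl)oct-7-en-1-yl]-1,2-dioxolan-3-yl]acetic acid | CC1(C)OB(OC1(C)C)/C=C/CCCCCC[C@@]1(C)C[C@](C)(CC(=O)O)OO1
F11 | step 23 | (4Z)-hept-4-en-1-yne | CC/C=C\CC#C
F12 | step 23 | (1E,4Z)-1-iodohepta-1,4-diene | CC/C=C\C/C=C/I
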